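The numbers in the tables are simulated on assumed constants; the scatter is artificial.

Late in the dawn run, at 25.0 min, I read 34.4 % intermediate and 38.6 % target, where at 2.00 min the target-to-intermediate ratio was 0.248. I take equal shares, a ratio of one, as the zero of the scale. Averaged over the last readings of the dawn, dusk and autumn runs, the ratio stands a little above that zero, at 1.10. I call this reading the late split: target per intermediate at the end of a run. It leaves the intermediate 47.6 % of the pair, meaning intermediate plus target.

| flask | starting material | reagent | remark | time |
|---|---|---|---|---|
| dawn | 20 mM | 26 mM | run made earlier |  |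
| dusk | 28 mM | 26 mM | run made earlier |  |
| autumn | 44 mM | 26 mM | run made earlier |  |
| theta | 20 mM | 26.0 mM | one stirred flow tank at steady state, fed with the mixture as stated, mean residence time 40 min |  |
| eta | 20 mM (fed, over 20.0 min) | 26.0 mM | all but starting material at the start; starting material goes in evenly over 20.0 min, the run ends at 40 min | 40 min |
| gamma | 20 mM | 26.0 mM | a closed flask charged with all of it at once and left for 40 min | 40 min |
| beta | 20 mM | 26.0 mM | a single well-mixed tank run continuously and read at steady state, 400 min in it on average |  |

| run | time / min | intermediate / % | target / % |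
|---|---|---|---|
| dawn | 2.00 | 23.8 | 5.9 |
| dawn | 6.00 | 33.4 | 22.0 |
| dawn | 12.0 | 33.8 | 33.4 |
| dawn | 15.0 | 35.4 | 35.4 |
| dawn | 25.0 | 34.4 | 38.6 |
| dusk | 2.00 | 22.9 | 5.8 |
| dusk | 4.00 | 30.2 | 12.8 |
| dusk | 6.00 | 30.5 | 17.6 |
| dusk | 12.0 | 30.5 | 30.5 |
| dusk | 25.0 | 31.1 | 33.4 |
| autumn | 2.00 | 22.8 | 4.4 |
| autumn | 4.00 | 23.7 | 12.1 |
| autumn | 6.00 | 25.4 | 17.2 |
| autumn | 12.0 | 23.1 | 21.9 |
| autumn | 25.0 | 21.0 | 23.3 |

(each reading ± 1 percentage point)

- the stated concentrations are those of everything mixed, before any reaction; amounts are the same in each set-up
- the feed brings no volume worth counting
- the earlier runs were made in a closed, stirred flask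

- the set-up with the highest amount of intermediate at the outlet or at the end, in percent of the starting material put in ("none" if the first two lie within 2 percentage points) (theta / eta / gamma / beta / none)
- amount of intermediate at the outlet or at the end, in percent of the starting material put in, theta
- amount of intermediate at the outlet or at the end, in percent of the starting material put in, eta
- amount of intermediate at the outlet or at the end, in percent of the starting material put in, gamma
- amount of intermediate at the outlet or at the end, in percent of the starting material put in, beta

Now the ledger. In the dawn run the limiting reagent by charge is the starting material, [starting material] = 20 mM against [reagent] = 26 mM. The first entry is the intermediate and the second the target, together 73.0 % of the charge at 25.0 min. The remaining 27.0 % stands in no column. Counting one reagent per member of the pair, the pair in the dawn run accounts for 14.6 mM of reagent; what the unread part took is not entered. The autumn run, with [starting material] = 44 mM, shows 19.5 mM of pair at 25.0 min, so 6.51 mM of its reagent stays unentered.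

Gamma is the dawn charge in a closed flask, left for 40 min. The dawn pair moved from 70.8 % at 15.0 min to 73.0 % at 25.0 min, so I carry it over unchanged and close the books with my own figure for gamma: pair times share, 34.7 %.

The forecast names gamma as best, with theta 23 %, eta 27 %, gamma 34 % and beta 22 %. For the tanks it argues that “a single mixed tank has a ceiling of 1/(1+√1.1)² ≈ 24%”.

The flask gives gamma as best at 33.8 %, then eta 30.6 %, theta 28.2 % and beta 22.4 %; theta lies 5.2 percentage points above the forecast, with 30.9 % of its starting material still at the outlet.

    starting material + reagent → intermediate + released group (k = 0.140 M⁻¹ s⁻¹)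
    intermediate ⇌ target (K = 1.10, k = 0.00350 s⁻¹)
    intermediate ⇌ isomer of the product (K = 2.90, k = 2.40 × 10⁻⁴ s⁻¹)
    reagent ⇌ dormant form (K = 2.50, k = 5.20 × 10⁻⁴ s⁻¹)

The late split, put on the gamma pair of 71.5 % at 40.0 min, gives 34.0 % intermediate. The neighbour of eta charged with 100 mM of reagent ends with a pair of 82.6 %, which the split divides into 39.3 % intermediate, and that flask holds 38.7 %.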